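Ask first what must stand in this flask at the end, then how fast it gets there.

| flask | substrate | gas phase | catalyst | remark | time |
|---|---|---|---|---|---|
| south-west | 0.050 M | 23 mM (held) | 0.33 mM | run made earlier |  |
| north-east | 0.050 M | 23 mM (held) | 1.3 mM | run made earlier |  |
| west | 0.075 M | 23 mM (held) | 0.65 mM | run made earlier |  |
| flask | 0.050 M | 23 mM (held) | 0.65 mM |  | 15 d |

- south-west (time / d: product / %): 1.04: 55.8; 3.00: 97.4; 6.00: 99.9; 8.00: 99.9; 12.0: 100.5
- north-east (time / d: product / %): 1.04: 84.3; 3.00: 100.3; 6.00: 100.5; 8.00: 99.1; 12.0: 98.4
- west (time / d: product / %): 1.04: 58.1; 3.00: 100.7; 6.00: 101.1; 8.00: 101.1; 12.0: 98.7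

(readings scatter by 1 percentage point)

- at the start none of the gas is dissolved
- the analysis behind the earlier runs scatters by 1 percentage point, standard deviation
- on the list of suspects stand: gas phase <-> dissolved gas; substrate + dissolved gas + catalyst -> catalyst + product
- the reaction counts as stopped when no species that holds the substrate changes by six tenths of a point or more over the second half of the time

* at 15 d, what has stopped the reaction, if anything has (it is still moving / all of the substrate has reacted / no working catalyst is left)
* product at 15 d, in percent of the substrate charged

The last readings of the earlier runs stand at 100.5%, 98.4% and 98.7%, so I expect this flask to end with its substrate converted. My doubt is catalyst death. But the south-west run made 152 turnovers, and this flask needs fewer, namely 76.9.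

How fast does it get there? The south-west run has the lower c(catalyst), 0.33 mM against 0.65 mM, so I take its pace as a slow estimate. From its first two readings I get 0.480 d, a value that carries their scatter. This is the clearing half-life, the time in which the unreacted substrate halves, a pseudo-first-order reading.

One objection remains. The early pace is not proportional to catalyst: at 1.04 d, 3.94 times the catalyst reads 84.3% against 55.8%. So I count from that first reading and ignore the time before it. By this estimate that leaves 29.1 half-lives in this flask, and 6.64 half-lives cut any remainder to a hundredth. I commit to full conversion.

The forecast says the same: all of the substrate has reacted, product 100%, noting that “Plateaus near 100% through 12 d show no product loss”.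

The flask gives 100% product at 15 d: all of the substrate has reacted, with 0% substrate remaining. At 3.00 d this flask holds 0.0812% substrate. Starting from its 11.1% at 1.50 d, the clearing half-life gives 1.27% at that time, which is more, so here it was indeed a slow estimate.

    gas phase ⇌ dissolved gas, rate k1*(csat - [dissolved gas]) (kL = 3.24 × 10⁻⁵ /s)
    substrate + dissolved gas + catalyst → catalyst + product (k = 2.94 /M²/s)

Read at 10 d instead, the neighbour flask has an estimated 18.7 half-lives, still above 6.64. Computed, it gives 100% product and 0% substrate left.

(All runs come from a simulation with constants of no real substance, and the scatter is random.)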